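## Retrosynthetic overview

1. Target 20 comes from O-demethylation of methyl tetronate 19. 19 comes from forming the side-chain C8–C9 bond of the E,E-diene by oxidative Heck vinylation of the terminal alkene of 18 with alkenylboronate 8.
2. 18 comes from forming the bond between ring C5 and side-chain C1, and the C5 (R) centre, by a proposed Pd-catalysed enantioselective C5 allylation of silyloxyfuran 14 with allylic carbonate 17 (the new step).
3. 17 comes from (S)-β-citronellene 15, which supplies the C6 (S) methyl centre, by E-selective allylic oxidation.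
4. 8 comes from 3-bromofuran 2 and a five-carbon alkynyl Grignard reagent, then methylalumination/iodination and borylation.
5. Rings: the furan is bought. The butenolide is the only ring built; it is closed first (step 6, lactonisation) and carried as its methyl ether.

Assumption: both enantiomers of β-citronellene and of the ANDEN-phenyl Trost ligand are purchasable; in step 11 the ligand enantiomer is the one that delivers 5R, and because the step is catalyst-controlled the first run settles the choice.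

## Route

Step 1
Reactants: 1 (5-chloropent-1-yn-1-yl)trimethylsilane; 2 3-bromofuran
Product: 4 [5-(furan-3-yl)pent-1-yn-1-yl]trimethylsilane, via [5-(trimethylsilyl)pent-4-yn-1-yl]magnesium chloride 3 (not isolated)
Conditions: Mg turnings (1.3 equiv), THF, 60 °C; then 2 (0.85 equiv), PdCl2(dppf) (2 mol%), THF, 0 → 40 °C
Reagents that add atoms: none
Why: Kumada–Corriu coupling, in which the primary alkyl Grignard reagent 3 transmetalates to the furyl–palladium bromide formed from 2 and the wide-bite-angle dppf ligand makes reductive elimination faster than β-hydride elimination, the C-silylated alkyne being inert to the Grignard reagent.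

Step 2
Reactants: 4 [5-(furan-3-yl)pent-1-yn-1-yl]trimethylsilane
Product: 5 3-(pent-4-yn-1-yl)furan
Conditions: K2CO3 (0.2 equiv), MeOH, 23 °C
Reagents that add atoms: none
Why: Protodesilylation, in which catalytic methoxide attacks silicon and only the sp-carbon–silicon bond is cleaved.

Step 3
Reactants: 5 3-(pent-4-yn-1-yl)furan
Product: 7 3-[(4E)-5-iodo-4-methylpent-4-en-1-yl]furan, via [(1E)-5-(furan-3-yl)-2-methylpent-1-en-1-yl]dimethylalane 6 (not isolated)
Conditions: Me3Al (2.0 equiv), Cp2ZrCl2 (0.25 equiv), CH2Cl2, 0 → 23 °C; then I2 (1.2 equiv), THF, −30 → 0 °C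
Reagents that add atoms: trimethylaluminium, C[Al](C)C; iodine, II
Why: Negishi zirconium-catalysed carboalumination adds CH3 and Al syn across the terminal alkyne with Al on the terminal carbon, and iodinolysis of the carbon–aluminium bond with retention gives the E-alkenyl iodide.

Step 4
Reactants: 7 3-[(4E)-5-iodo-4-methylpent-4-en-1-yl]furan
Product: 8 2-[(1E)-5-(furan-3-yl)-2-methylpent-1-en-1-yl]-4,4,5,5-tetramethyl-1,3,2-dioxaborolane
Conditions: B2pin2 (1.1 equiv), PdCl2(PPh3)2 (3 mol%), PPh3 (6 mol%), KOPh (1.5 equiv), toluene, 50 °C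
Reagents that add atoms: bis(pinacolato)diboron, CC1(C)OB(OC1(C)C)B1OC(C)(C)C(C)(C)O1
Why: Miyaura borylation, in which oxidative addition of the alkenyl iodide, phenoxide-assisted transmetalation with B2pin2 and reductive elimination all proceed with retention of the E geometry.

Step 5
Reactants: 9 ethyl 2-methyl-3-oxobutanoate
Product: 11 ethyl 4-bromo-2-methyl-3-oxobutanoate, via ethyl 2-bromo-2-methyl-3-oxobutanoate 10 (not isolated)
Conditions: Br2 (1.0 equiv), CHCl3, 0 → 23 °C, 16 h; concentrate, use crude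
Reagents that add atoms: bromine, BrBr
Why: Electrophilic bromination of the β-keto ester enol gives the 2-bromo ester 10 first, and the HBr formed transfers the bromine to the terminal carbon to give the more stable 4-bromo ester 11.

Step 6
Reactants: 11 ethyl 4-bromo-2-methyl-3-oxobutanoate
Product: 12 4-hydroxy-3-methylfuran-2(5H)-one (3-methyltetronic acid)
Conditions: neat, 130 °C, 2 h; crystallise
Reagents that add atoms: none
Why: Thermal lactonisation, in which the ester carbonyl oxygen displaces the primary bromide and bromide dealkylates the resulting oxonium ion to leave the enolised β-keto lactone, closing the butenolide ring.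

Step 7
Reactants: 12 4-hydroxy-3-methylfuran-2(5H)-one
Product: 13 4-methoxy-3-methylfuran-2(5H)-one
Conditions: Me2SO4 (1.1 equiv), K2CO3 (1.5 equiv), acetone, reflux
Reagents that add atoms: dimethyl sulfate, COS(=O)(=O)OC
Why: O-Alkylation of the vinylogous acid (pKa about 4) by the hard electrophile dimethyl sulfate gives the 4-O-methyl tetronate.

Step 8
Reactants: 13 4-methoxy-3-methylfuran-2(5H)-one
Product: 14 tert-butyl[(4-methoxy-3-methylfuran-2-yl)oxy]dimethylsilane
Conditions: TBSOTf (1.1 equiv), Et3N (1.5 equiv), CH2Cl2, 0 °C; filter through basic alumina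
Reagents that add atoms: tert-butyldimethylsilyl trifluoromethanesulfonate, CC(C)(C)[Si](C)(C)OS(=O)(=O)C(F)(F)F
Why: Soft enolisation, in which silylation of the lactone carbonyl oxygen acidifies the C5 hydrogen and triethylamine removes it to give the aromatic 2-silyloxyfuran.

Step 9
Reactants: 15 (3S)-3,7-dimethylocta-1,6-diene ((S)-β-citronellene)
Product: 16 (2E,6S)-2,6-dimethylocta-2,7-dien-1-ol
Conditions: SeO2 (10 mol%), salicylic acid (10 mol%), t-BuOOH (70% in water, 3 equiv), CH2Cl2, 23 °C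
Reagents that add atoms: tert-butyl hydroperoxide, CC(C)(C)OO
Why: Sharpless SeO2/t-BuOOH allylic oxidation (ene reaction then [2,3]-sigmatropic shift) attacks the electron-rich trisubstituted alkene and oxidises the methyl group trans to the chain, giving the E-allylic alcohol while the vinyl group and the C6 (S) centre bought with 15 stay untouched.

Step 10
Reactants: 16 (2E,6S)-2,6-dimethylocta-2,7-dien-1-ol
Product: 17 (2E,6S)-2,6-dimethylocta-2,7-dien-1-yl methyl carbonate
Conditions: ClCO2Me (1.3 equiv), pyridine (2 equiv), CH2Cl2, 0 °C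
Reagents that add atoms: methyl chloroformate, COC(=O)Cl
Why: Acylation of the primary allylic alcohol by the chloroformate (carbonate formation) installs a leaving group that releases its own base on ionisation.

Step 11
Reactants: 17 (2E,6S)-2,6-dimethylocta-2,7-dien-1-yl methyl carbonate; 14 tert-butyl[(4-methoxy-3-methylfuran-2-yl)oxy]dimethylsilane
Product: 18 (5R)-5-[(2E,6S)-2,6-dimethylocta-2,7-dien-1-yl]-4-methoxy-3-methylfuran-2(5H)-one
Conditions: Pd2(dba)3·CHCl3 (2.5 mol%), ANDEN-phenyl Trost ligand (6.5 mol%, one enantiomer, chosen for 5R), 14 (1.3 equiv), 1,4-dioxane, 20 °C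
Reagents that add atoms: none
Why: Proposed new method: zerovalent palladium ionises 17 to a syn-configured 2-methyl-π-allyl complex, the methoxide released on decarboxylation desilylates 14 to a 4-methoxyfuran-2-olate held as an ion pair in the chiral ligand pocket, and this planar dienolate attacks the unsubstituted allyl terminus through C5 (C3 is blocked by its methyl group and C5 attack restores the conjugated tetronate), with one enantioface selected by hydrogen bonding of the furanolate oxygen to a ligand amide N–H so that C5 is set R under essentially base-free conditions that cannot epimerise it, and with the 2E alkene kept because capture is faster than syn/anti isomerisation; the closest known reaction types are the Tsuji–Trost asymmetric allylic alkylation of prochiral enolates and silyl enol ethers that sets tertiary α-carbonyl stereocentres and the C5-selective vinylogous Mukaiyama reactions of 2-silyloxyfurans.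

Step 12
Reactants: 18 (5R)-5-[(2E,6S)-2,6-dimethylocta-2,7-dien-1-yl]-4-methoxy-3-methylfuran-2(5H)-one; 8 2-[(1E)-5-(furan-3-yl)-2-methylpent-1-en-1-yl]-4,4,5,5-tetramethyl-1,3,2-dioxaborolane
Product: 19 (5R)-5-[(2E,6S,7E,9E)-13-(furan-3-yl)-2,6,10-trimethyltrideca-2,7,9-trien-1-yl]-4-methoxy-3-methylfuran-2(5H)-one
Conditions: Pd(OAc)2 (10 mol%), 1,2-bis(phenylsulfinyl)ethane (10 mol%), 8 (1.5 equiv), 2,6-dimethyl-1,4-benzoquinone (1.5 equiv), AcOH (4 equiv), 1,4-dioxane, 35 °C
Reagents that add atoms: none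
Why: Oxidative boron-Heck vinylation under divalent palladium/bis-sulfoxide catalysis, in which the alkenyl group of 8 transmetalates to palladium, adds to the terminal carbon of the vinyl group of 18 and β-hydride elimination towards the new alkenyl group gives the conjugated E,E-diene, the sulfoxide ligand and quinone suppressing Pd–H re-insertion so that the adjacent C6 centre and the alkene positions are not scrambled.

Step 13
Reactants: 19 (5R)-5-[(2E,6S,7E,9E)-13-(furan-3-yl)-2,6,10-trimethyltrideca-2,7,9-trien-1-yl]-4-methoxy-3-methylfuran-2(5H)-one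
Product: 20 (5R)-5-[(2E,6S,7E,9E)-13-(furan-3-yl)-2,6,10-trimethyltrideca-2,7,9-trien-1-yl]-4-hydroxy-3-methylfuran-2(5H)-one
Conditions: NaSPh (3 equiv), degassed DMF, 60 °C, dark; then 1 M HCl, 0 °C
Reagents that add atoms: none
Why: SN2 demethylation of the vinylogous methyl ester by the soft thiophenolate with the tetronate anion as leaving group, thiophenolate being too weak a base to remove the C5 hydrogen, so the C5 centre, the diene and the furan survive.

## Compound list

1 | (5-chloropent-1-yn-1-yl)trimethylsilane | C[Si](C)(C)C#CCCCCl | starting material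
2 | 3-bromofuran | Brc1ccoc1 | starting material
3 | [5-(trimethylsilyl)pent-4-yn-1-yl]magnesium chloride | C[Si](C)(C)C#CCCC[Mg]Cl | intermediate
4 | [5-(furan-3-yl)pent-1-yn-1-yl]trimethylsilane | C[Si](C)(C)C#CCCCc1ccoc1 | intermediate
5 | 3-(pent-4-yn-1-yl)furan | C#CCCCc1ccoc1 | intermediate
6 | [(1E)-5-(furan-3-yl)-2-methylpent-1-en-1-yl]dimethylalane | C[Al](C)/C=C(\C)CCCc1ccoc1 | intermediate
7 | 3-[(4E)-5-iodo-4-methylpent-4-en-1-yl]furan | I/C=C(\C)CCCc1ccoc1 | intermediate
8 | 2-[(1E)-5-(furan-3-yl)-2-methylpent-1-en-1-yl]-4,4,5,5-tetramethyl-1,3,2-dioxaborolane | CC1(C)OB(/C=C(\C)CCCc2ccoc2)OC1(C)C | intermediate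
9 | ethyl 2-methyl-3-oxobutanoate | CCOC(=O)C(C)C(C)=O | starting material
10 | ethyl 2-bromo-2-methyl-3-oxobutanoate | CCOC(=O)C(C)(Br)C(C)=O | intermediate
11 | ethyl 4-bromo-2-methyl-3-oxobutanoate | CCOC(=O)C(C)C(=O)CBr | intermediate
12 | 4-hydroxy-3-methylfuran-2(5H)-one (3-methyltetronic acid) | CC1=C(O)COC1=O | intermediate
13 | 4-methoxy-3-methylfuran-2(5H)-one | CC1=C(OC)COC1=O | intermediate
14 | tert-butyl[(4-methoxy-3-methylfuran-2-yl)oxy]dimethylsilane | COc1coc(O[Si](C)(C)C(C)(C)C)c1C | intermediate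
15 | (3S)-3,7-dimethylocta-1,6-diene ((S)-β-citronellene) | CC(C)=CCC[C@H](C)C=C | starting material
16 | (2E,6S)-2,6-dimethylocta-2,7-dien-1-ol | OC/C(C)=C/CC[C@H](C)C=C | intermediate
17 | (2E,6S)-2,6-dimethylocta-2,7-dien-1-yl methyl carbonate | COC(=O)OC/C(C)=C/CC[C@H](C)C=C | intermediate
18 | (5R)-5-[(2E,6S)-2,6-dimethylocta-2,7-dien-1-yl]-4-methoxy-3-methylfuran-2(5H)-one | CC1=C(OC)[C@@H](C/C(C)=C/CC[C@H](C)C=C)OC1=O | intermediate
19 | (5R)-5-[(2E,6S,7E,9E)-13-(furan-3-yl)-2,6,10-trimethyltrideca-2,7,9-trien-1-yl]-4-methoxy-3-methylfuran-2(5H)-one | CC1=C(OC)[C@@H](C/C(C)=C/CC[C@H](C)/C=C/C=C(\C)CCCc2ccoc2)OC1=O | intermediate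
20 | (5R)-5-[(2E,6S,7E,9E)-13-(furan-3-yl)-2,6,10-trimethyltrideca-2,7,9-trien-1-yl]-4-hydroxy-3-methylfuran-2(5H)-one | CC1=C(O)[C@@H](C/C(C)=C/CC[C@H](C)/C=C/C=C(\C)CCCc2ccoc2)OC1=O | target

## Step count and risks

Total step count: 13. Longest linear sequence: 7 steps (9 → 11 → 12 → 13 → 14 → 18 → 19 → 20, steps 5, 6, 7, 8, 11, 12, 13). The other branches are 6 steps from 1 and 5 steps from 15.

**Step 11 (the proposed new allylation).** The risks are:
- the level of enantioselection at C5;
- competing C3- or O-allylation of the furanolate;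
- loss of the 2E geometry if the 2-methylallyl complex undergoes syn/anti isomerisation before capture;
- intramolecular allylpalladation of the C7 vinyl group (an octa-2,7-dienyl system) if the mixture is warmed.

Fallback, known chemistry only, setting out from 16 and coming back at 18: 16 is brominated (CBr4, PPh3) to (2E,6S)-1-bromo-2,6-dimethylocta-2,7-diene F1. The sodium enolate (NaN(SiMe3)2, THF, −78 °C) of (4S)-4-benzyl-3-{[(4-methoxybenzyl)oxy]acetyl}-1,3-oxazolidin-2-one F2, itself made from (S)-4-benzyloxazolidin-2-one, n-BuLi and (4-methoxybenzyloxy)acetyl chloride, is alkylated by F1 on the face away from the benzyl group (Evans–Crimmins glycolate alkylation). This gives (4S)-4-benzyl-3-{(2R,4E,8S)-2-[(4-methoxybenzyl)oxy]-4,8-dimethyldeca-4,9-dienoyl}-1,3-oxazolidin-2-one F3. MeOMgBr removes the auxiliary to give methyl (2R,4E,8S)-2-[(4-methoxybenzyl)oxy]-4,8-dimethyldeca-4,9-dienoate F4. DDQ unmasks methyl (2R,4E,8S)-2-hydroxy-4,8-dimethyldeca-4,9-dienoate F5. Propanoyl chloride and pyridine give methyl (2R,4E,8S)-4,8-dimethyl-2-(propanoyloxy)deca-4,9-dienoate F6. Dieckmann cyclisation (LiN(SiMe3)2, THF, −78 °C) closes (5R)-5-[(2E,6S)-2,6-dimethylocta-2,7-dien-1-yl]-4-hydroxy-3-methylfuran-2(5H)-one F7. O-Methylation as in step 7 gives 18.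

**Step 12 (oxidative Heck vinylation).** The risks are:
- slow transmetalation of the trisubstituted alkenylboronate, with protodeboronation or homocoupling;
- sluggish insertion into the α-branched alkene;
- palladation of the furan.

Fallback, cross-coupling in place of C–H vinylation, setting out from 15 and coming back at 19: mCPBA epoxidises only the trisubstituted alkene of 15 to 2,2-dimethyl-3-[(3S)-3-methylpent-4-en-1-yl]oxirane F8 (both oxirane epimers; that centre is destroyed later), which removes the ring-closing pathway. Cross-metathesis with 4,4,5,5-tetramethyl-2-vinyl-1,3,2-dioxaborolane (second-generation Grubbs catalyst RuCl2(=CHPh)(PCy3)(H2IMes)) gives 2-[(1E,3S)-5-(3,3-dimethyloxiran-2-yl)-3-methylpent-1-en-1-yl]-4,4,5,5-tetramethyl-1,3,2-dioxaborolane F9. Suzuki–Miyaura coupling with iodide 7 (Pd(PPh3)4, aqueous K3PO4, THF) gives 3-[(4E,6E,8S)-10-(3,3-dimethyloxiran-2-yl)-4,8-dimethyldeca-4,6-dien-1-yl]furan F10. H5IO6 cleaves the epoxide to (4S,5E,7E)-11-(furan-3-yl)-4,8-dimethylundeca-5,7-dienal F11. Wittig reaction with Ph3P=C(CH3)CO2Et gives ethyl (2E,6S,7E,9E)-13-(furan-3-yl)-2,6,10-trimethyltrideca-2,7,9-trienoate F12. (i-Bu)2AlH reduces it to (2E,6S,7E,9E)-13-(furan-3-yl)-2,6,10-trimethyltrideca-2,7,9-trien-1-ol F13. ClCO2Me and pyridine give (2E,6S,7E,9E)-13-(furan-3-yl)-2,6,10-trimethyltrideca-2,7,9-trien-1-yl methyl carbonate F14. Allylation of 14 with F14 under the conditions of step 11 gives 19.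

**Step 13 (demethylation).** The risks are:
- incomplete SN2 cleavage of the hindered vinylogous ester;
- thiol addition to the diene during acidic work-up;
- C5 epimerisation if the medium turns basic.

Fallback, a fluoride-labile ether in place of the methyl ether, setting out from 12 and coming back at 20: Mitsunobu O-alkylation of 12 with 2-(trimethylsilyl)ethanol (PPh3, DIAD) gives 3-methyl-4-[2-(trimethylsilyl)ethoxy]furan-2(5H)-one F15. TBSOTf and Et3N give tert-butyldimethyl({3-methyl-4-[2-(trimethylsilyl)ethoxy]furan-2-yl}oxy)silane F16. Allylation with 17 as in step 11 gives (5R)-5-[(2E,6S)-2,6-dimethylocta-2,7-dien-1-yl]-3-methyl-4-[2-(trimethylsilyl)ethoxy]furan-2(5H)-one F17. Vinylation with 8 as in step 12 gives (5R)-5-[(2E,6S,7E,9E)-13-(furan-3-yl)-2,6,10-trimethyltrideca-2,7,9-trien-1-yl]-3-methyl-4-[2-(trimethylsilyl)ethoxy]furan-2(5H)-one F18. Bu4NF in THF at 0 °C attacks silicon and triggers β-elimination to give 20 without heat or thiolate.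

## Further compounds

F1 | step 11 | (2E,6S)-1-bromo-2,6-dimethylocta-2,7-diene | BrC/C(C)=C/CC[C@H](C)C=C
F2 | step 11 | (4S)-4-benzyl-3-{[(4-methoxybenzyl)oxy]acetyl}-1,3-oxazolidin-2-one | COc1ccc(COCC(=O)N2[C@@H](Cc3ccccc3)COC2=O)cc1
F3 | step 11 | (4S)-4-benzyl-3-{(2R,4E,8S)-2-[(4-methoxybenzyl)oxy]-4,8-dimethyldeca-4,9-dienoyl}-1,3-oxazolidin-2-one | COc1ccc(CO[C@H](C/C(C)=C/CC[C@H](C)C=C)C(=O)N2[C@@H](Cc3ccccc3)COC2=O)cc1
F4 | step 11 | methyl (2R,4E,8S)-2-[(4-methoxybenzyl)oxy]-4,8-dimethyldeca-4,9-dienoate | COc1ccc(CO[C@H](C/C(C)=C/CC[C@H](C)C=C)C(=O)OC)cc1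
F5 | step 11 | methyl (2R,4E,8S)-2-hydroxy-4,8-dimethyldeca-4,9-dienoate | O[C@H](C/C(C)=C/CC[C@H](C)C=C)C(=O)OC
F6 | step 11 | methyl (2R,4E,8S)-4,8-dimethyl-2-(propanoyloxy)deca-4,9-dienoate | CCC(=O)O[C@H](C/C(C)=C/CC[C@H](C)C=C)C(=O)OC
F7 | step 11 | (5R)-5-[(2E,6S)-2,6-dimethylocta-2,7-dien-1-yl]-4-hydroxy-3-methylfuran-2(5H)-one | CC1=C(O)[C@@H](C/C(C)=C/CC[C@H](C)C=C)OC1=O
F8 | step 12 | 2,2-dimethyl-3-[(3S)-3-methylpent-4-en-1-yl]oxirane | CC1(C)OC1CC[C@H](C)C=C
F9 | step 12 | 2-[(1E,3S)-5-(3,3-dimethyloxiran-2-yl)-3-methylpent-1-en-1-yl]-4,4,5,5-tetramethyl-1,3,2-dioxaborolane | CC1(C)OC1CC[C@H](C)/C=C/B1OC(C)(C)C(C)(C)O1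
F10 | step 12 | 3-[(4E,6E,8S)-10-(3,3-dimethyloxiran-2-yl)-4,8-dimethyldeca-4,6-dien-1-yl]furan | CC1(C)OC1CC[C@H](C)/C=C/C=C(\C)CCCc1ccoc1
F11 | step 12 | (4S,5E,7E)-11-(furan-3-yl)-4,8-dimethylundeca-5,7-dienal | O=CCC[C@H](C)/C=C/C=C(\C)CCCc1ccoc1
F12 | step 12 | ethyl (2E,6S,7E,9E)-13-(furan-3-yl)-2,6,10-trimethyltrideca-2,7,9-trienoate | CCOC(=O)/C(C)=C/CC[C@H](C)/C=C/C=C(\C)CCCc1ccoc1
F13 | step 12 | (2E,6S,7E,9E)-13-(furan-3-yl)-2,6,10-trimethyltrideca-2,7,9-trien-1-ol | OC/C(C)=C/CC[C@H](C)/C=C/C=C(\C)CCCc1ccoc1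
F14 | step 12 | (2E,6S,7E,9E)-13-(furan-3-yl)-2,6,10-trimethyltrideca-2,7,9-trien-1-yl methyl carbonate | COC(=O)OC/C(C)=C/CC[C@H](C)/C=C/C=C(\C)CCCc1ccoc1
F15 | step 13 | 3-methyl-4-[2-(trimethylsilyl)ethoxy]furan-2(5H)-one | CC1=C(OCC[Si](C)(C)C)COC1=O
F16 | step 13 | tert-butyldimethyl({3-methyl-4-[2-(trimethylsilyl)ethoxy]furan-2-yl}oxy)silane | Cc1c(OCC[Si](C)(C)C)coc1O[Si](C)(C)C(C)(C)C
F17 | step 13 | (5R)-5-[(2E,6S)-2,6-dimethylocta-2,7-dien-1-yl]-3-methyl-4-[2-(trimethylsilyl)ethoxy]furan-2(5H)-one | CC1=C(OCC[Si](C)(C)C)[C@@H](C/C(C)=C/CC[C@H](C)C=C)OC1=O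
F18 | step 13 | (5R)-5-[(2E,6S,7E,9E)-13-(furan-3-yl)-2,6,10-trimethyltrideca-2,7,9-trien-1-yl]-3-methyl-4-[2-(trimethylsilyl)ethoxy]furan-2(5H)-one | CC1=C(OCC[Si](C)(C)C)[C@@H](C/C(C)=C/CC[C@H](C)/C=C/C=C(\C)CCCc2ccoc2)OC1=O
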